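The synthesis rests on opening ring C'' of unit 2 (the 6''-linked 7''-methoxyflavone) at C8a''–O1'', C4a''–C4'' and O1''–C2''. The feature exploited is that O1'' (on C8a'') and carbonyl carbon C4'' (on C4a'') are ortho neighbours, with the C5'' oxygen flanking C4a''. A C4a''–C8a'' aryne polarised by a C5'' methoxy group therefore takes up both atoms regioselectively. In one operation the aryne is spliced into the CO–OH bond of an arylpropiolic acid and the resulting phenoxide closes the pyranone. The precursor is an ortho-silylaryl triflate already bearing the isopropyl-protected acacetin unit. Silicon is installed before a Negishi biaryl coupling, so no organolithium meets a flavone.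

Key step: step 11

Assumption: the SMILES gives no descriptor for the hindered C8–C6'' axis and the molecule has no stereocentre, so the racemate about this axis is taken as the target; unprimed and singly primed locants refer to unit 1 (acacetin part), doubly and triply primed ones to unit 2.

Step 1
Reactants: 1 phloroglucinol; 2 ethyl 3-(4-methoxyphenyl)-3-oxopropanoate
Product: 3 acacetin (5,7-dihydroxy-2-(4-methoxyphenyl)chromen-4-one)
Conditions: neat, 240 °C
Reagents that add atoms: none
Why: The catalyst-free thermal condensation of a phenol with a β-keto ester (Mentzer pyrone synthesis) proceeds by C-acylation and cyclodehydration, and the threefold symmetry of 1 leaves no regiochemical choice.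

Step 2
Reactants: 3 acacetin
Product: 4 5,7-diisopropoxy-2-(4-methoxyphenyl)chromen-4-one
Conditions: i-PrBr (excess), Cs2CO3, DMF, 70 °C
Reagents that add atoms: 2-bromopropane, CC(C)Br
Why: Williamson etherification with Cs2CO3 in warm DMF and excess secondary bromide should be forcing enough to alkylate the hydrogen-bonded C5 hydroxyl as well as the acidic C7 hydroxyl.

Step 3
Reactants: 4 5,7-diisopropoxy-2-(4-methoxyphenyl)chromen-4-one
Product: 5 8-iodo-5,7-diisopropoxy-2-(4-methoxyphenyl)chromen-4-one
Conditions: NIS (1.05 equiv), TFA (cat.), MeCN, 0 °C → rt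
Reagents that add atoms: N-iodosuccinimide, O=C1CCC(=O)N1I
Why: In this electrophilic aromatic iodination ring A is the most electron-rich ring, C8 is the usual halogenation site of 5,7-dialkoxyflavones, and C6 is shielded by two isopropoxy groups.

Step 4
Reactants: 6 4-bromo-3,5-dimethoxyphenol
Product: 7 4-bromo-2-iodo-3,5-dimethoxyphenol
Conditions: NIS (1.0 equiv), MeCN, −20 → 0 °C
Reagents that add atoms: N-iodosuccinimide, O=C1CCC(=O)N1I
Why: This is electrophilic aromatic iodination ortho to a free phenol, and because C2 and C6 of 6 are equivalent by symmetry, one equivalent of reagent should give a single monoiodide.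

Step 5
Reactants: 7 4-bromo-2-iodo-3,5-dimethoxyphenol
Product: 10 4-bromo-3,5-dimethoxy-2-(trimethylsilyl)phenol, via O-trimethylsilyl ether 8 (not isolated), via aryllithium 9 (not isolated)
Conditions: HMDS, THF, 65 °C, then concentrate; n-BuLi (1.05 equiv), THF, −78 °C; aq. NH4Cl
Reagents that add atoms: hexamethyldisilazane, C[Si](C)(C)N[Si](C)(C)C
Why: O-silylation, halogen–lithium exchange and retro-Brook (O to C) silyl migration form the standard entry to ortho-silylphenols, and here iodine exchanges far faster than bromine at −78 °C while the aryllithium is consumed intramolecularly before it can scramble with the C4 bromide.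

Step 6
Reactants: 10 4-bromo-3,5-dimethoxy-2-(trimethylsilyl)phenol
Product: 11 [6-(benzyloxy)-3-bromo-2,4-dimethoxyphenyl]trimethylsilane
Conditions: BnBr, K2CO3, DMF, rt
Reagents that add atoms: benzyl bromide, BrCc1ccccc1
Why: Williamson etherification under mild carbonate conditions leaves the aryl–silicon bond intact and installs a group that resists n-BuLi at −78 °C and is later removed under neutral conditions.

Step 7
Reactants: 11 [6-(benzyloxy)-3-bromo-2,4-dimethoxyphenyl]trimethylsilane; 5 8-iodo-5,7-diisopropoxy-2-(4-methoxyphenyl)chromen-4-one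
Product: 14 8-[4-(benzyloxy)-2,6-dimethoxy-3-(trimethylsilyl)phenyl]-5,7-diisopropoxy-2-(4-methoxyphenyl)chromen-4-one, via aryllithium 12 (not isolated), via arylzinc chloride 13 (not isolated)
Conditions: 11, n-BuLi, THF, −78 °C; ZnCl2, −78 °C → rt; then 5, Pd2(dba)3 (cat.), RuPhos, THF/NMP, 70 °C
Reagents that add atoms: none
Why: Bromine–lithium exchange, transmetalation to zinc and Negishi coupling on zerovalent palladium with a bulky dialkylbiarylphosphine is an established way to tetra-ortho-substituted biaryls, the arylzinc leaves the chromenone carbonyl alone, and the C8–C6'' axis forms as a racemate.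

Step 8
Reactants: 14 8-[4-(benzyloxy)-2,6-dimethoxy-3-(trimethylsilyl)phenyl]-5,7-diisopropoxy-2-(4-methoxyphenyl)chromen-4-one
Product: 15 8-[4-hydroxy-2,6-dimethoxy-3-(trimethylsilyl)phenyl]-5,7-diisopropoxy-2-(4-methoxyphenyl)chromen-4-one
Conditions: H2 (1 atm), Pd/C, EtOAc, rt
Reagents that add atoms: none
Why: Catalytic hydrogenolysis of the benzyl aryl ether is neutral and should spare the acid- and fluoride-sensitive aryl–silicon bond, the isopropyl ethers and the flavone C2=C3 bond.

Step 9
Reactants: 15 8-[4-hydroxy-2,6-dimethoxy-3-(trimethylsilyl)phenyl]-5,7-diisopropoxy-2-(4-methoxyphenyl)chromen-4-one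
Product: 16 4-[5,7-diisopropoxy-2-(4-methoxyphenyl)-4-oxochromen-8-yl]-3,5-dimethoxy-2-(trimethylsilyl)phenyl trifluoromethanesulfonate
Conditions: PhNTf2, DBU, MeCN, 40 °C
Reagents that add atoms: N-phenylbis(trifluoromethanesulfonimide), O=S(=O)(C(F)(F)F)N(c1ccccc1)S(=O)(=O)C(F)(F)F
Why: O-triflylation of the hindered phenoxide with the mild donor PhNTf2 is the usual last step toward ortho-silylaryl triflates and is preferred to Tf2O because the nucleophilic chromenone carbonyl oxygen is not attacked.

Step 10
Reactants: 17 1-(benzyloxy)-4-ethynylbenzene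
Product: 19 3-[4-(benzyloxy)phenyl]propiolic acid, via lithium acetylide 18 (not isolated)
Conditions: n-BuLi, THF, −78 °C; CO2; aq. HCl
Reagents that add atoms: carbon dioxide, O=C=O
Why: Deprotonation of the terminal alkyne and carboxylation of the lithium acetylide with CO2 is the textbook route to arylpropiolic acids.

Step 11
Reactants: 16 4-[5,7-diisopropoxy-2-(4-methoxyphenyl)-4-oxochromen-8-yl]-3,5-dimethoxy-2-(trimethylsilyl)phenyl trifluoromethanesulfonate; 19 3-[4-(benzyloxy)phenyl]propiolic acid
Product: 22 8-{2-[4-(benzyloxy)phenyl]-5,7-dimethoxy-4-oxochromen-6-yl}-5,7-diisopropoxy-2-(4-methoxyphenyl)chromen-4-one, via aryne 20 (not isolated), via ortho-hydroxyaryl ynone 21 (not isolated)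
Conditions: 19 (1.2 equiv), CsF (4 equiv), THF (0.02 M), 125 °C, sealed tube
Reagents that add atoms: none
Why: Fluoride strips the silyl group and triflate departs to give aryne 20, the carboxylate of 19 adds through oxygen to C8a'', the aryl anion left on C4a'' attacks the neighbouring ester carbonyl, and the strained four-membered alkoxide opens to the phenoxide of ynone 21, which sets C8a''–O1'' and C4a''–C4''. The closest known reaction type is the formal insertion of arynes into the acyl C–O bond of carboxylic acids to give ortho-hydroxyaryl ketones, which with arylpropiolic acids runs on to flavones. Ring C'' closes by 6-endo-dig oxa-Michael addition of the C8a'' phenoxide to the ynone terminus C2'' (bond O1''–C2''), the mode preferred by such phenoxides in aprotic media, and the proton of the acid ends up on C3''. No stereocentre is created and the C8–C6'' axis stays racemic. The step needs one sense of addition to an unsymmetrical aryne, and this is secured by the C5'' methoxy group, whose inductive pull distorts the triple bond so that nucleophiles attack the remote carbon C8a'', which is also sterically open because C8'' carries only hydrogen. It also needs acyl transfer to outrun protonation of the aryl anion, which heat, high dilution and only a slight excess of acid favour, and since the ring oxygen is fixed by the carbon it attacks, the 8''-linked isomer of unit 2 cannot arise.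

Step 12
Reactants: 22 8-{2-[4-(benzyloxy)phenyl]-5,7-dimethoxy-4-oxochromen-6-yl}-5,7-diisopropoxy-2-(4-methoxyphenyl)chromen-4-one
Product: 23 8-[5-hydroxy-2-(4-hydroxyphenyl)-7-methoxy-4-oxochromen-6-yl]-5,7-dihydroxy-2-(4-methoxyphenyl)chromen-4-one (target)
Conditions: BCl3 (excess), C6HMe5, CH2Cl2, −78 → 0 °C; then H2O
Reagents that add atoms: none
Why: In this Lewis-acid ether cleavage the isopropyl and benzyl aryl ethers ionise readily, the C5'' methyl ether is activated by chelation of boron between O5'' and the C4'' carbonyl, the unchelated methyl ethers at C7'' and C4' should resist BCl3 at or below 0 °C, and pentamethylbenzene traps the benzyl cation.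

Compound list
1 | phloroglucinol (benzene-1,3,5-triol) | Oc1cc(O)cc(O)c1 | starting material
2 | ethyl 3-(4-methoxyphenyl)-3-oxopropanoate | CCOC(=O)CC(=O)c1ccc(OC)cc1 | starting material
3 | acacetin, 5,7-dihydroxy-2-(4-methoxyphenyl)chromen-4-one | COc1ccc(-c2cc(=O)c3c(O)cc(O)cc3o2)cc1 | intermediate
4 | 5,7-diisopropoxy-2-(4-methoxyphenyl)chromen-4-one | COc1ccc(-c2cc(=O)c3c(OC(C)C)cc(OC(C)C)cc3o2)cc1 | intermediate
5 | 8-iodo-5,7-diisopropoxy-2-(4-methoxyphenyl)chromen-4-one | COc1ccc(-c2cc(=O)c3c(OC(C)C)cc(OC(C)C)c(I)c3o2)cc1 | intermediate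
6 | 4-bromo-3,5-dimethoxyphenol | COc1cc(O)cc(OC)c1Br | starting material
7 | 4-bromo-2-iodo-3,5-dimethoxyphenol | COc1cc(O)c(I)c(OC)c1Br | intermediate
8 | (4-bromo-2-iodo-3,5-dimethoxyphenoxy)trimethylsilane | COc1cc(O[Si](C)(C)C)c(I)c(OC)c1Br | intermediate
9 | [3-bromo-2,4-dimethoxy-6-(trimethylsilyloxy)phenyl]lithium | COc1cc(O[Si](C)(C)C)c([Li])c(OC)c1Br | intermediate
10 | 4-bromo-3,5-dimethoxy-2-(trimethylsilyl)phenol | COc1cc(O)c([Si](C)(C)C)c(OC)c1Br | intermediate
11 | [6-(benzyloxy)-3-bromo-2,4-dimethoxyphenyl]trimethylsilane | COc1cc(OCc2ccccc2)c([Si](C)(C)C)c(OC)c1Br | intermediate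
12 | [4-(benzyloxy)-2,6-dimethoxy-3-(trimethylsilyl)phenyl]lithium | COc1cc(OCc2ccccc2)c([Si](C)(C)C)c(OC)c1[Li] | intermediate
13 | [4-(benzyloxy)-2,6-dimethoxy-3-(trimethylsilyl)phenyl]zinc chloride | COc1cc(OCc2ccccc2)c([Si](C)(C)C)c(OC)c1[Zn]Cl | intermediate
14 | 8-[4-(benzyloxy)-2,6-dimethoxy-3-(trimethylsilyl)phenyl]-5,7-diisopropoxy-2-(4-methoxyphenyl)chromen-4-one | COc1ccc(-c2cc(=O)c3c(OC(C)C)cc(OC(C)C)c(-c4c(OC)cc(OCc5ccccc5)c([Si](C)(C)C)c4OC)c3o2)cc1 | intermediate
15 | 8-[4-hydroxy-2,6-dimethoxy-3-(trimethylsilyl)phenyl]-5,7-diisopropoxy-2-(4-methoxyphenyl)chromen-4-one | COc1ccc(-c2cc(=O)c3c(OC(C)C)cc(OC(C)C)c(-c4c(OC)cc(O)c([Si](C)(C)C)c4OC)c3o2)cc1 | intermediate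
16 | 4-[5,7-diisopropoxy-2-(4-methoxyphenyl)-4-oxochromen-8-yl]-3,5-dimethoxy-2-(trimethylsilyl)phenyl trifluoromethanesulfonate | C[Si](C)(C)c1c(OS(=O)(=O)C(F)(F)F)cc(OC)c(-c2c(OC(C)C)cc(OC(C)C)c3c(=O)cc(-c4ccc(OC)cc4)oc23)c1OC | intermediate
17 | 1-(benzyloxy)-4-ethynylbenzene | C#Cc1ccc(OCc2ccccc2)cc1 | starting material
18 | lithium [4-(benzyloxy)phenyl]acetylide | [Li]C#Cc1ccc(OCc2ccccc2)cc1 | intermediate
19 | 3-[4-(benzyloxy)phenyl]propiolic acid | OC(=O)C#Cc1ccc(OCc2ccccc2)cc1 | intermediate
20 | 8-(3,4-didehydro-2,6-dimethoxyphenyl)-5,7-diisopropoxy-2-(4-methoxyphenyl)chromen-4-one (C4a''–C8a'' aryne) | COC1=C(c2c(OC(C)C)cc(OC(C)C)c3c(=O)cc(-c4ccc(OC)cc4)oc23)C(OC)=CC#C1 | intermediate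
21 | 8-(3-{3-[4-(benzyloxy)phenyl]prop-2-ynoyl}-4-hydroxy-2,6-dimethoxyphenyl)-5,7-diisopropoxy-2-(4-methoxyphenyl)chromen-4-one | COc1cc(O)c(C(=O)C#Cc2ccc(OCc3ccccc3)cc2)c(OC)c1-c1c(OC(C)C)cc(OC(C)C)c2c(=O)cc(-c3ccc(OC)cc3)oc12 | intermediate
22 | 8-{2-[4-(benzyloxy)phenyl]-5,7-dimethoxy-4-oxochromen-6-yl}-5,7-diisopropoxy-2-(4-methoxyphenyl)chromen-4-one | COc1ccc(-c2cc(=O)c3c(OC(C)C)cc(OC(C)C)c(-c4c(OC)cc5oc(-c6ccc(OCc7ccccc7)cc6)cc(=O)c5c4OC)c3o2)cc1 | intermediate
23 | 8-[5-hydroxy-2-(4-hydroxyphenyl)-7-methoxy-4-oxochromen-6-yl]-5,7-dihydroxy-2-(4-methoxyphenyl)chromen-4-one (CNP0253922.0) | COc1ccc(-c2cc(=O)c3c(O)cc(O)c(-c4c(OC)cc5oc(-c6ccc(O)cc6)cc(=O)c5c4O)c3o2)cc1 | target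

Total step count: 12.
Longest linear sequence: 8 steps (6 → 7 → 10 → 11 → 14 → 15 → 16 → 22 → 23). The branch from 1 through 3, 4 and 5 is equally long.

The three steps most likely to fail

Risk 1 (step 11). Three processes could erode the step:
- The C4a'' aryl anion may be protonated before it reaches the ester carbonyl, which amounts to plain O-arylation of the acid.
- The propiolate may decarboxylate at 125 °C.
- The phenoxide may close in the 5-exo mode.

The fallback avoids the aryne and sets out from phenol 15. ipso-Iododesilylation with ICl (CH2Cl2, −78 °C) replaces silicon by iodine at C4a'' and should give the ortho-iodophenol 8-(4-hydroxy-3-iodo-2,6-dimethoxyphenyl)-5,7-diisopropoxy-2-(4-methoxyphenyl)chromen-4-one F1. A carbonylative Sonogashira coupling–cyclisation of F1 with alkyne 17 under CO (PdCl2(dppf), Et2NH, 100 °C) is a known flavone synthesis from ortho-iodophenols. It builds C4a''–C4'' through an acylpalladium species and O1''–C2'' through amine-mediated 6-endo closure, and it comes back to the route at 22.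

Risk 2 (step 7). The palladium centre has to carry two di-ortho-oxygenated aryl groups. Transmetalation and reductive elimination may then be so slow that protodezincation of the arylzinc and hydrodeiodination of the flavone take over.

The fallback reverses the polarity and sets out from iodide 5. Borylation with pinacolborane (PdCl2(MeCN)2, SPhos, Et3N, dioxane, 80 °C) should give the isolable boronate 5,7-diisopropoxy-2-(4-methoxyphenyl)-8-(4,4,5,5-tetramethyl-1,3,2-dioxaborolan-2-yl)chromen-4-one F2. Suzuki–Miyaura coupling of F2 with bromide 11 itself (Pd(OAc)2, SPhos, K3PO4, toluene/H2O, 100 °C) places oxidative addition on the dimethoxyaryl bromide. It needs no organolithium or organozinc stage and comes back to the route at 14.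

Risk 3 (step 12). Four ethers must fall and two must stay. Three processes could spoil this balance:
- Cleavage of the hindered C7 isopropyl ether may stay incomplete.
- Boron held at O7 may reach across the axis and take off the C7'' methyl group.
- The liberated benzyl cation may re-attack the electron-rich rings.

The fallback splits the deprotection by mechanism and sets out from 22. Hydrogenolysis (H2, Pd/C, EtOAc/THF, rt) removes the benzyl group without any cation and should give 8-[2-(4-hydroxyphenyl)-5,7-dimethoxy-4-oxochromen-6-yl]-5,7-diisopropoxy-2-(4-methoxyphenyl)chromen-4-one F3. AlCl3 (CH2Cl2, 0 °C → rt) is known to cleave isopropyl aryl ethers and peri-chelated methyl ethers while sparing ordinary aryl methyl ethers. It then frees O5, O7 and O5'' and comes back to the route at 23.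

Further compounds
F1 | step 11 | 8-(4-hydroxy-3-iodo-2,6-dimethoxyphenyl)-5,7-diisopropoxy-2-(4-methoxyphenyl)chromen-4-one | COc1ccc(-c2cc(=O)c3c(OC(C)C)cc(OC(C)C)c(-c4c(OC)cc(O)c(I)c4OC)c3o2)cc1
F2 | step 7 | 5,7-diisopropoxy-2-(4-methoxyphenyl)-8-(4,4,5,5-tetramethyl-1,3,2-dioxaborolan-2-yl)chromen-4-one | COc1ccc(-c2cc(=O)c3c(OC(C)C)cc(OC(C)C)c(B4OC(C)(C)C(C)(C)O4)c3o2)cc1
F3 | step 12 | 8-[2-(4-hydroxyphenyl)-5,7-dimethoxy-4-oxochromen-6-yl]-5,7-diisopropoxy-2-(4-methoxyphenyl)chromen-4-one | COc1ccc(-c2cc(=O)c3c(OC(C)C)cc(OC(C)C)c(-c4c(OC)cc5oc(-c6ccc(O)cc6)cc(=O)c5c4OC)c3o2)cc1
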